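Assumption: "Mutafran C" is read as mutafuran C and the SMILES is taken as definitive: a trans-2,5-disubstituted oxolane, (2R) at the carbon bearing the ester chain and (5S) at the carbon bearing the enyne.

**Retrosynthetic overview**
1. Last bond: the C(sp)–C(sp2) bond of the enyne, by Sonogashira coupling of an oxolanyl alkyne with (1E,9E)-1,10-dibromodeca-1,9-diene in excess; the untouched end is the target's bromoalkene.
2. The dibromodiene comes from cyclooctene: ozonolysis to octanedial, then twofold Takai bromo-olefination.
3. The alkyne comes from the trans-oxolane-2-carbaldehyde by one-carbon homologation.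
4. The oxolane (the only ring, formed once) comes from a 2-substituted 3,4-dihydro-2H-pyran by oxidative ring contraction: a reagent-controlled 1,2-shift of the ring oxygen that sets C5.
5. The dihydropyran comes from resolved (S)-dihydropyranylmethanol (sets C2) and methyl acrylate, by iodination and Giese addition.

**Route**

Step 1
Reactants: 1 rac-(3,4-dihydro-2H-pyran-2-yl)methanol
Product: 2 rac-(3,4-dihydro-2H-pyran-2-yl)methyl acetate
Conditions: Ac2O, pyridine, DMAP (cat.), CH2Cl2, 0 °C to rt
Reagents that add atoms: acetic anhydride, CC(=O)OC(C)=O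
Why: DMAP-catalysed O-acetylation of a primary alcohol under basic conditions that the acid-sensitive enol ether tolerates; no stereocentre is set.

Step 2
Reactants: 2 rac-(3,4-dihydro-2H-pyran-2-yl)methyl acetate
Product: 3 [(2S)-3,4-dihydro-2H-pyran-2-yl]methanol
Conditions: porcine pancreatic lipase, phosphate buffer pH 7.2/acetone 9:1, rt, stopped at 35–40% conversion; chromatography on Et3N-washed silica
Reagents that add atoms: none
Why: Lipase-catalysed kinetic resolution by ester hydrolysis, in which the (S)-acetate is cleaved faster (as I recall for this substrate with this enzyme) and the unreacted (R)-enantiomer of 2 is removed; this fixes the centre that becomes C2 of the oxolane.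

Step 3
Reactants: 3 [(2S)-3,4-dihydro-2H-pyran-2-yl]methanol
Product: 4 (2S)-2-(iodomethyl)-3,4-dihydro-2H-pyran
Conditions: PPh3, I2, imidazole premixed in CH2Cl2, 0 °C; then 3, 0 °C to rt
Reagents that add atoms: iodine, II
Why: Appel (Garegg–Samuelsson) iodination by SN2 displacement of the alkoxyphosphonium at the primary carbon; preforming the phosphonium and buffering with imidazole keeps free iodine and acid away from the enol ether, and the stereocentre is untouched.

Step 4
Reactants: 4 (2S)-2-(iodomethyl)-3,4-dihydro-2H-pyran; 5 methyl acrylate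
Product: 6 methyl 4-[(2R)-3,4-dihydro-2H-pyran-2-yl]butanoate
Conditions: 5 (5 equiv), (Me3Si)3SiH (1.3 equiv, slow addition), AIBN (10 mol%), toluene, 80 °C
Reagents that add atoms: none
Why: Giese radical conjugate addition: the silyl radical abstracts iodine, the nucleophilic primary radical adds to the acrylate β-carbon and the adduct radical takes H from the silane; the electron-rich enol ether and the stereocentre are not involved (the descriptor changes to R by priority only).

Step 5
Reactants: 6 methyl 4-[(2R)-3,4-dihydro-2H-pyran-2-yl]butanoate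
Product: 7 methyl 4-[(2R,5S)-5-formyloxolan-2-yl]butanoate
Conditions: (R,R)-ArI(OH)OTs (1.2 equiv; Ar = 2,6-bis{[(2R)-1-methoxy-1-oxopropan-2-yl]oxy}phenyl, prepared beforehand from its diacetate and TsOH·H2O), H2O (3 equiv), CH2Cl2/CF3CH2OH 10:1, −78 °C, 6 added slowly; NaHCO3 quench; used crude
Reagents that add atoms: water, O
Why: Proposed new method: a reagent-controlled oxidative ring contraction of a cyclic enol ether, in which the electrophilic trivalent iodine adds to C5, water caps the oxocarbenium carbon C6, and the ring oxygen then makes a 1,2-shift from C6 to C5 anti to the departing iodoarene (inversion at C5), so that the former C6 leaves the ring as the formyl group; the face of C5 taken by iodine therefore fixes C5 of the oxolane, attack anti to the C2 side chain (the diequatorial adduct) gives the 2,5-trans product, and the C2-symmetric lactate arms of the (R,R)-reagent are meant to enforce that face over the weak bias of the remote C2 substituent; the closest known reactions are the Tl(NO3)3- and PhI(OH)OTs-mediated ring contractions of glycals and 3,4-dihydro-2H-pyran to 2,5-anhydro-aldoses and tetrahydrofurfural acetals (achiral reagents, stereocontrol by ring substituents) and the enantioselective oxidative rearrangements of styrenes with lactate-derived λ3-iodanes.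

Step 6
Reactants: 7 methyl 4-[(2R,5S)-5-formyloxolan-2-yl]butanoate
Product: 8 methyl 4-[(2R,5S)-5-ethynyloxolan-2-yl]butanoate
Conditions: dimethyl (1-diazo-2-oxopropyl)phosphonate (1.3 equiv), K2CO3 (2 equiv), MeOH, 0 °C to rt; cis isomer removed by chromatography
Reagents that add atoms: dimethyl (1-diazo-2-oxopropyl)phosphonate, CC(=O)C(=[N+]=[N-])P(=O)(OC)OC
Why: Ohira–Bestmann (Seyferth–Gilbert) homologation: the diazomethylphosphonate anion olefinates the aldehyde and the diazoalkene loses N2 with 1,2-hydride shift to the terminal alkyne; cold K2CO3/MeOH leaves the methyl ester unchanged and normally does not epimerise the α-alkoxy centre.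

Step 7
Reactants: 9 (Z)-cyclooctene
Product: 11 octanedial, via cyclooctene ozonide 10 (not isolated)
Conditions: O3, CH2Cl2, −78 °C; then PPh3, −78 °C to rt
Reagents that add atoms: ozone, [O-][O+]=O
Why: Criegee ozonolysis of the cis-alkene, with reductive cleavage of the ozonide by PPh3, unveils both aldehydes of the C8 chain at once.

Step 8
Reactants: 11 octanedial
Product: 12 (1E,9E)-1,10-dibromodeca-1,9-diene
Conditions: CHBr3 (4 equiv), CrBr2 (12 equiv), THF, 50 °C
Reagents that add atoms: bromoform, BrC(Br)Br
Why: Twofold Takai olefination: the gem-dichromium carbenoid formed from bromoform and divalent chromium adds to each aldehyde and anti elimination gives the (E)-bromoalkene; CrBr2 in place of CrCl2 avoids halide scrambling.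

Step 9
Reactants: 8 methyl 4-[(2R,5S)-5-ethynyloxolan-2-yl]butanoate; 12 (1E,9E)-1,10-dibromodeca-1,9-diene
Product: 13 methyl 4-[(2R,5S)-5-[(3E,11E)-12-bromododeca-3,11-dien-1-yn-1-yl]oxolan-2-yl]butanoate (mutafuran C)
Conditions: 12 (4 equiv, excess recovered), Pd(PPh3)4 (5 mol%), CuI (10 mol%), i-Pr2NH, degassed THF, rt to 40 °C
Reagents that add atoms: none
Why: Sonogashira coupling: zerovalent palladium inserts into one C–Br bond with retention of E geometry, the copper acetylide transmetalates and reductive elimination gives the enyne; the excess of the C2-symmetric dibromide keeps the reaction at mono-coupling and leaves the second (E)-bromoalkene as the target's terminus.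

**Compound list**
1 | rac-(3,4-dihydro-2H-pyran-2-yl)methanol | OCC1CCC=CO1 | starting material
2 | rac-(3,4-dihydro-2H-pyran-2-yl)methyl acetate | CC(=O)OCC1CCC=CO1 | intermediate
3 | [(2S)-3,4-dihydro-2H-pyran-2-yl]methanol | OC[C@@H]1CCC=CO1 | intermediate
4 | (2S)-2-(iodomethyl)-3,4-dihydro-2H-pyran | IC[C@@H]1CCC=CO1 | intermediate
5 | methyl acrylate | COC(=O)C=C | starting material
6 | methyl 4-[(2R)-3,4-dihydro-2H-pyran-2-yl]butanoate | COC(=O)CCC[C@@H]1CCC=CO1 | intermediate
7 | methyl 4-[(2R,5S)-5-formyloxolan-2-yl]butanoate | COC(=O)CCC[C@@H]1CC[C@@H](C=O)O1 | intermediate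
8 | methyl 4-[(2R,5S)-5-ethynyloxolan-2-yl]butanoate | COC(=O)CCC[C@@H]1CC[C@@H](C#C)O1 | intermediate
9 | (Z)-cyclooctene | C1CCCC/C=C\C1 | starting material
10 | cyclooctene ozonide (9,10,11-trioxabicyclo[6.2.1]undecane) | O1OC2CCCCCCC1O2 | intermediate
11 | octanedial | O=CCCCCCCC=O | intermediate
12 | (1E,9E)-1,10-dibromodeca-1,9-diene | Br/C=C/CCCCCC/C=C/Br | intermediate
13 | methyl 4-[(2R,5S)-5-[(3E,11E)-12-bromododeca-3,11-dien-1-yn-1-yl]oxolan-2-yl]butanoate (mutafuran C) | COC(=O)CCC[C@@H]1CC[C@@H](C#C/C=C/CCCCCC/C=C/Br)O1 | target

**Step count**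
Total: 9 steps. Longest linear sequence: 7 steps (steps 1–6 and 9).

**Steps most likely to fail, with fallbacks**

Step 5 (the proposed ring contraction). The facial control by the chiral iodane may be modest or of the wrong sense, and the liberated TsOH may hydrate the enol ether. The antipodal reagent is the first check. A side benefit if reagent control holds: residual (R)-material from step 2 ends up as the cis-oxolane and is removed with it.

The fallback sets out from 6 and comes back at 7, using a stepwise contraction through a discrete, separable leaving-group intermediate. Epoxidation–methanolysis of the enol ether with mCPBA in MeOH at 0 °C gives the trans hydroxy acetals. The isomer with the hydroxyl anti to the side chain, methyl 4-[(2R,5R,6R)-5-hydroxy-6-methoxyoxan-2-yl]butanoate F1, is separated on silica. Tf2O and pyridine in CH2Cl2 at −20 °C give the equatorial triflate methyl 4-[(2R,5R,6R)-6-methoxy-5-(trifluoromethylsulfonyloxy)oxan-2-yl]butanoate F2. Warming F2 in MeOH with 2,6-lutidine at 40 °C triggers the established solvolytic ring contraction of pyranoside 2-sulfonates (ring oxygen anti to the leaving group, inversion at C5). This gives the acetal methyl 4-[(2R,5S)-5-(dimethoxymethyl)oxolan-2-yl]butanoate F3, and cold aqueous TFA unmasks 7.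

Step 8 (twofold Takai bromo-olefination). Bromoform is the least reliable Takai partner, and E/Z erosion counts twice. The fallback sets out from 11 and comes back at 12. Ohira–Bestmann homologation at both ends (2.6 equiv reagent, K2CO3, MeOH) gives deca-1,9-diyne F4. Twofold hydrozirconation with Cp2Zr(H)Cl in THF at rt, then NBS at 0 °C, gives 12 with the E geometry fixed by syn addition.

Step 9 (desymmetrising Sonogashira). The bromoalkene is sluggish, and double coupling or alkyne dimerisation can erode the yield. The fallback sets out from 11 and 8 and comes back at 13, with the two ends differentiated instead of statistical. Mono-Takai iodo-olefination of 11 (CHI3 1 equiv, CrCl2, THF, 0 °C) gives (8E)-9-iodonon-8-enal F5. Sonogashira coupling of 8 with F5 (PdCl2(PPh3)2, CuI, i-Pr2NH, THF, rt, 1:1) gives the enyne aldehyde methyl 4-[(2R,5S)-5-[(3E)-11-oxoundec-3-en-1-yn-1-yl]oxolan-2-yl]butanoate F6. A final Takai bromo-olefination (CHBr3, CrBr2, THF) gives 13.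

**Further compounds**
F1 | step 5 | methyl 4-[(2R,5R,6R)-5-hydroxy-6-methoxyoxan-2-yl]butanoate | COC(=O)CCC[C@@H]1CC[C@@H](O)[C@H](OC)O1
F2 | step 5 | methyl 4-[(2R,5R,6R)-6-methoxy-5-(trifluoromethylsulfonyloxy)oxan-2-yl]butanoate | COC(=O)CCC[C@@H]1CC[C@@H](OS(=O)(=O)C(F)(F)F)[C@H](OC)O1
F3 | step 5 | methyl 4-[(2R,5S)-5-(dimethoxymethyl)oxolan-2-yl]butanoate | COC(=O)CCC[C@@H]1CC[C@@H](C(OC)OC)O1
F4 | step 8 | deca-1,9-diyne | C#CCCCCCCC#C
F5 | step 9 | (8E)-9-iodonon-8-enal | O=CCCCCCC/C=C/I
F6 | step 9 | methyl 4-[(2R,5S)-5-[(3E)-11-oxoundec-3-en-1-yn-1-yl]oxolan-2-yl]butanoate | COC(=O)CCC[C@@H]1CC[C@@H](C#C/C=C/CCCCCCC=O)O1
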